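**Plan**

Numbering used: chroman O1, C2, C3, C4, C4a–C8a; indenone C1–C7a; C1' is the CH2 between C2 and C6.

1. Retrosynthesis: the pyran ring of the chroman is cut last, at C4a–C4 and O1–C2 (phenol + β,β-disubstituted enal → 2H-chromene, then C3=C4 hydrogenation). Before that: the C3–C4 unit (cross-metathesis), the C6–C1' bond together with the C4 oxygen (allyl Grignard, oxidative 1,3-transposition), C4–C5 of the cyclohexenone (aldol) and C5–C6 (alkyllithium + lactone).
2. Forward order: the cyclopentane with both methyl-bearing quaternary carbons is present from the start (bicyclo[3.3.0]octanedione); it is desymmetrised, cut to a δ-lactone, closed to the cyclohexenone, given its C6 side chain, and the chroman is formed last as the fragment union.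
3. Feature that allows the key event: the free ortho carbon (future C4a) next to the phenol OH, with the para position blocked by OMe and the other ortho position by CH3, is a 1,3-C,O-bis-nucleophile. The C4–C3–C2 segment with fully substituted C2 maps onto the carbonyl, α and β carbons of an enal, a 1,3-bis-electrophile. Their union closes the pyran ring.
4. Stereochemistry: cis C3a/C7a come from a meso ketone by enantioselective deprotonation with a chiral lithium amide. C2 is set in the ring-closing step by a chiral Brønsted acid (catalyst control, remote from the ring stereocentres).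
5. Helpers: a TBS ether on the tertiary alcohol, a phenylboronic acid template in the key step (released in the same flask), and the chromene C3=C4 double bond (removed by hydrogenation).

Key step: step 12

Assumption: compound 1 is taken as a catalogue compound, and the sense of induction of the chiral lithium amide (step 3) and of the chiral acid (step 12) is taken from the closest analogies; if either is opposite, the enantiomeric amide or acid is used.

**Route**

Step 1
Reactants: 1 cis-1,5-dimethylbicyclo[3.3.0]octane-3,7-dione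
Product: 2 mono-ethylene ketal of 1 (meso)
Conditions: HOCH2CH2OH (1.0 equiv), p-TsOH (cat.), benzene, reflux, Dean–Stark
Reagents that add atoms: ethane-1,2-diol, OCCO
Why: Acid-catalysed ketalisation with one equivalent of diol protects one of the two equivalent ketones (acetal protection); the diketone and bis-ketal that form alongside should be separable and recyclable.

Step 2
Reactants: 2 mono-ethylene ketal of 1
Product: 5 cis-1,5-dimethylbicyclo[3.3.0]octan-3-one, via hydrazone 3 (not isolated), via deoxygenated ketal 4 (not isolated)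
Conditions: N2H4·H2O, KOH, diethylene glycol, 130 then 200 °C; then 2 M HCl, THF, rt
Reagents that add atoms: water, O
Why: Wolff–Kishner reduction (Huang-Minlon modification) removes the free carbonyl through its hydrazone while the base-stable dioxolane survives, and the acidic work-up hydrolyses the acetal to the meso ketone.

Step 3
Reactants: 5 cis-1,5-dimethylbicyclo[3.3.0]octan-3-one
Product: 6 (1R,5S)-1,5-dimethyl-3-(trimethylsilyloxy)bicyclo[3.3.0]oct-2-ene
Conditions: (R,R)-bis(1-phenylethyl)amine, n-BuLi, LiCl, TMSCl (in situ quench), THF, −100 °C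
Reagents that add atoms: chlorotrimethylsilane, C[Si](C)(C)Cl
Why: Enantioselective deprotonation of a meso ketone by a chiral lithium amide with internal silyl quench removes one of the two enantiotopic α-protons, so the chiral base fixes the absolute configuration of both quaternary carbons (future C3a and C7a).

Step 4
Reactants: 6 (1R,5S)-1,5-dimethyl-3-(trimethylsilyloxy)bicyclo[3.3.0]oct-2-ene
Product: 8 (4aS,7aS)-4a,7a-dimethylhexahydrocyclopenta[c]pyran-3(1H)-one, via hydroxy acid 7 (not isolated)
Conditions: O3, CH2Cl2/MeOH, −78 °C; NaBH4, −78 °C to rt; then 1 M HCl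
Reagents that add atoms: ozone, [O-][O+]=O
Why: Ozonolysis of the silyl enol ether cleaves the ring to an aldehyde and a carboxylic acid, borohydride reduces the aldehyde, and the hydroxy acid lactonises on acidification without touching the quaternary centres.

Step 5
Reactants: 9 4-bromo-2-methylbutan-2-ol
Product: 10 (4-bromo-2-methylbutan-2-yl)oxy(tert-butyl)dimethylsilane
Conditions: TBSOTf, 2,6-lutidine, CH2Cl2, 0 °C to rt
Reagents that add atoms: tert-butyldimethylsilyl trifluoromethanesulfonate, CC(C)(C)[Si](C)(C)OS(=O)(=O)C(F)(F)F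
Why: A silyl triflate with a hindered base silylates the tertiary alcohol (protection), giving an ether that should survive the organolithium, chromium and acid steps.

Step 6
Reactants: 8 (4aS,7aS)-4a,7a-dimethylhexahydrocyclopenta[c]pyran-3(1H)-one; 10 (4-bromo-2-methylbutan-2-yl)oxy(tert-butyl)dimethylsilane
Product: 12 5-(tert-butyldimethylsilyloxy)-1-[(1S,2S)-2-(hydroxymethyl)-1,2-dimethylcyclopentyl]-5-methylhexan-2-one (in equilibrium with its cyclic hemiketal), via alkyllithium 11 (not isolated)
Conditions: 10, Li (1% Na), Et2O, −20 °C; then 8, THF, −78 °C; aq. NH4Cl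
Reagents that add atoms: none
Why: Reductive lithiation of the primary bromide and addition of one equivalent of the alkyllithium to the δ-lactone at low temperature should stop at the ketone stage, because the tetrahedral lithium alkoxide persists until work-up (organolithium addition to a lactone).

Step 7
Reactants: 12 5-(tert-butyldimethylsilyloxy)-1-[(1S,2S)-2-(hydroxymethyl)-1,2-dimethylcyclopentyl]-5-methylhexan-2-one
Product: 13 (1S,2S)-2-[5-(tert-butyldimethylsilyloxy)-5-methyl-2-oxohexyl]-1,2-dimethylcyclopentane-1-carbaldehyde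
Conditions: Dess–Martin periodinane, NaHCO3, CH2Cl2, rt
Reagents that add atoms: none
Why: Dess–Martin oxidation of the neopentyl primary alcohol, drained from the hemiketal equilibrium, gives a non-enolisable aldehyde.

Step 8
Reactants: 13 (1S,2S)-2-[5-(tert-butyldimethylsilyloxy)-5-methyl-2-oxohexyl]-1,2-dimethylcyclopentane-1-carbaldehyde
Product: 14 (3aS,7aR)-6-[2-(tert-butyldimethylsilyloxy)-2-methylpropyl]-3a,7a-dimethyl-1,2,3,3a,4,7a-hexahydro-5H-inden-5-one
Conditions: KOH, MeOH, rt then 50 °C
Reagents that add atoms: none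
Why: Intramolecular aldol condensation in which only the ketone can enolise and only its chain-side enolate reaches the aldehyde through a six-membered transition state, so a single cyclohexenone should form on the already fixed cis ring fusion.

Step 9
Reactants: 14 (3aS,7aR)-6-[2-(tert-butyldimethylsilyloxy)-2-methylpropyl]-3a,7a-dimethyl-1,2,3,3a,4,7a-hexahydro-5H-inden-5-one; 15 2-methylallylmagnesium chloride
Product: 16 (3aS,7aR)-6-[2-(tert-butyldimethylsilyloxy)-2-methylpropyl]-3a,7a-dimethyl-5-(2-methylprop-2-en-1-yl)-2,3,3a,4,5,7a-hexahydro-1H-inden-5-ol (mixture of epimers at the carbinol carbon)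
Conditions: THF, −78 to 0 °C; aq. NH4Cl
Reagents that add atoms: none
Why: Allylic Grignard reagents add 1,2 to enone carbonyls through a cyclic transition state (Grignard addition); the new carbinol centre is of no consequence because it becomes sp2 in step 10.

Step 10
Reactants: 16 (3aS,7aR)-6-[2-(tert-butyldimethylsilyloxy)-2-methylpropyl]-3a,7a-dimethyl-5-(2-methylprop-2-en-1-yl)-2,3,3a,4,5,7a-hexahydro-1H-inden-5-ol
Product: 17 (3aS,7aS)-5-[2-(tert-butyldimethylsilyloxy)-2-methylpropyl]-3a,7a-dimethyl-6-(2-methylprop-2-en-1-yl)-1,2,3,3a,7,7a-hexahydro-4H-inden-4-one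
Conditions: pyridinium chlorochromate [C5H5NH][CrO3Cl], 4 Å molecular sieves, CH2Cl2, rt
Reagents that add atoms: pyridinium chlorochromate, [O-][Cr](=O)(=O)Cl.c1cc[nH+]cc1 (delivers the carbonyl oxygen)
Why: Babler–Dauben oxidative 1,3-transposition, in which the tertiary allylic chromate ester undergoes a [3,3] shift to the secondary allylic chromate at C4 and is oxidised to the tetrasubstituted enone.

Step 11
Reactants: 17 (3aS,7aS)-5-[2-(tert-butyldimethylsilyloxy)-2-methylpropyl]-3a,7a-dimethyl-6-(2-methylprop-2-en-1-yl)-1,2,3,3a,7,7a-hexahydro-4H-inden-4-one; 18 (E)-but-2-enal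
Product: 19 (2E)-4-{(3aS,7aS)-5-[2-(tert-butyldimethylsilyloxy)-2-methylpropyl]-3a,7a-dimethyl-4-oxo-2,3,3a,4,7,7a-hexahydro-1H-inden-6-yl}-3-methylbut-2-enal (the Z isomer may accompany it and serves equally)
Conditions: 18 (excess), second-generation Hoveyda–Grubbs catalyst [RuCl2(H2IMes)(=CH-C6H4-2-OiPr)] (cat.), 1,4-benzoquinone (cat.), CH2Cl2, 40 °C
Reagents that add atoms: none
Why: Olefin cross-metathesis of the 1,1-disubstituted alkene with an excess of the enal partner should give the β,β-disubstituted enal, the tetrasubstituted enone alkene being inert to the ruthenium carbene.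

Step 12
Reactants: 19 (2E)-4-{(3aS,7aS)-5-[2-(tert-butyldimethylsilyloxy)-2-methylpropyl]-3a,7a-dimethyl-4-oxo-2,3,3a,4,7,7a-hexahydro-1H-inden-6-yl}-3-methylbut-2-enal; 20 4-methoxy-2-methylphenol
Product: 23 (3aS,7aS)-5-[2-(tert-butyldimethylsilyloxy)-2-methylpropyl]-6-{[(2S)-6-methoxy-2,8-dimethyl-2H-chromen-2-yl]methyl}-3a,7a-dimethyl-1,2,3,3a,7,7a-hexahydro-4H-inden-4-one, via benzodioxaborin 21 (not isolated), via quinone methide 22 (not isolated)
Conditions: PhB(OH)2 (1.1 equiv), (R)-3,3'-bis(2,4,6-triisopropylphenyl)-BINOL N-triflylphosphoramide (10 mol %), 4 Å molecular sieves, toluene, 25 to 45 °C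
Reagents that add atoms: none
Why: Proposed new method: phenylboronic acid ties the phenol oxygen and the aldehyde into cyclic boronate 21, which delivers the aldehyde carbon (C4) to the only free ortho carbon, and the chiral acid then ionises the benzylic C4–O bond to vinyl ortho-quinone methide 22, held as its protonated form in a contact ion pair with the chiral phosphoramide anion. The pyran ring closes by oxa-6π electrocyclisation of this cisoid oxatriene (O1 onto C2, formally a 6-endo collapse of the allyl cation onto the phenolic oxygen), which forms the O1–C2 bond and the quaternary centre. The closest known reaction types are the phenylboronic acid-mediated ortho-specific condensation of phenols with β,β-disubstituted enals to 2H-chromenes (thermal, racemic) and the chiral N-triflylphosphoramide-catalysed cyclisation of ortho-hydroxyaryl allylic alcohols to 2,2-disubstituted 2H-chromenes through chiral ion pairs; the proposal merges them so that closure occurs below the temperature of the uncatalysed pathway. C2 is set by the catalyst (facial selection within the ion pair, the E and Z forms of the allyl cation equilibrating before closure), while C3a and C7a are five bonds away and should exert no bias. The step needs ortho regiochemistry (boron template, para position blocked by OMe, other ortho position blocked by CH3), 1,2- rather than 1,4-attack on the enal (β,β-disubstitution) and reaction at the enal rather than the enone (tetrasubstituted, flanked by a quaternary carbon), all secured by the substrates.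

Step 13
Reactants: 23 (3aS,7aS)-5-[2-(tert-butyldimethylsilyloxy)-2-methylpropyl]-6-{[(2S)-6-methoxy-2,8-dimethyl-2H-chromen-2-yl]methyl}-3a,7a-dimethyl-1,2,3,3a,7,7a-hexahydro-4H-inden-4-one
Product: 24 (3aS,7aS)-5-[2-(tert-butyldimethylsilyloxy)-2-methylpropyl]-6-{[(2R)-6-methoxy-2,8-dimethyl-3,4-dihydro-2H-chromen-2-yl]methyl}-3a,7a-dimethyl-1,2,3,3a,7,7a-hexahydro-4H-inden-4-one
Conditions: H2 (1 atm), 5% Pd/C, EtOAc, rt
Reagents that add atoms: none
Why: Heterogeneous catalytic hydrogenation should reduce the cis-disubstituted styrenic C3=C4 bond and leave the hindered tetrasubstituted enone alkene; no stereocentre is touched (the descriptor at C2 changes only through the priority rules).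

Step 14
Reactants: 24 (3aS,7aS)-5-[2-(tert-butyldimethylsilyloxy)-2-methylpropyl]-6-{[(2R)-6-methoxy-2,8-dimethyl-3,4-dihydro-2H-chromen-2-yl]methyl}-3a,7a-dimethyl-1,2,3,3a,7,7a-hexahydro-4H-inden-4-one
Product: 25 (3aS,7aS)-5-(2-hydroxy-2-methylpropyl)-6-{[(2R)-6-methoxy-2,8-dimethyl-3,4-dihydro-2H-chromen-2-yl]methyl}-3a,7a-dimethyl-1,2,3,3a,7,7a-hexahydro-4H-inden-4-one (CNP0224132.1)
Conditions: HF·pyridine, THF/pyridine, 0 °C to rt
Reagents that add atoms: none
Why: Fluoride cleaves the tertiary silyl ether (deprotection) under non-basic conditions, which avoids vinylogous β-elimination of the chroman oxygen.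

**Compound list**

1 | cis-1,5-dimethylbicyclo[3.3.0]octane-3,7-dione | O=C1C[C@@]2(C)CC(=O)C[C@@]2(C)C1 | starting material
2 | mono-ethylene ketal of 1 (one carbonyl as 1,3-dioxolane, cis-fused, meso) | O=C1C[C@@]2(C)CC3(OCCO3)C[C@@]2(C)C1 | intermediate
3 | hydrazone of 2 | NN=C1C[C@@]2(C)CC3(OCCO3)C[C@@]2(C)C1 | intermediate
4 | ethylene ketal of cis-1,5-dimethylbicyclo[3.3.0]octan-3-one | C1C[C@@]2(C)CC3(OCCO3)C[C@@]2(C)C1 | intermediate
5 | cis-1,5-dimethylbicyclo[3.3.0]octan-3-one (meso) | O=C1C[C@@]2(C)CCC[C@@]2(C)C1 | intermediate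
6 | (1R,5S)-1,5-dimethyl-3-(trimethylsilyloxy)bicyclo[3.3.0]oct-2-ene | C[Si](C)(C)OC1=C[C@@]2(C)CCC[C@@]2(C)C1 | intermediate
7 | 2-[(1S,2S)-2-(hydroxymethyl)-1,2-dimethylcyclopentyl]acetic acid | OC[C@@]1(C)CCC[C@@]1(C)CC(=O)O | intermediate
8 | (4aS,7aS)-4a,7a-dimethylhexahydrocyclopenta[c]pyran-3(1H)-one | O1C[C@@]2(C)CCC[C@@]2(C)CC1=O | intermediate
9 | 4-bromo-2-methylbutan-2-ol | CC(C)(O)CCBr | starting material
10 | (4-bromo-2-methylbutan-2-yl)oxy(tert-butyl)dimethylsilane | CC(C)(CCBr)O[Si](C)(C)C(C)(C)C | intermediate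
11 | [3-(tert-butyldimethylsilyloxy)-3-methylbutyl]lithium | [Li]CCC(C)(C)O[Si](C)(C)C(C)(C)C | intermediate
12 | 5-(tert-butyldimethylsilyloxy)-1-[(1S,2S)-2-(hydroxymethyl)-1,2-dimethylcyclopentyl]-5-methylhexan-2-one | OC[C@@]1(C)CCC[C@@]1(C)CC(=O)CCC(C)(C)O[Si](C)(C)C(C)(C)C | intermediate
13 | (1S,2S)-2-[5-(tert-butyldimethylsilyloxy)-5-methyl-2-oxohexyl]-1,2-dimethylcyclopentane-1-carbaldehyde | O=C[C@@]1(C)CCC[C@@]1(C)CC(=O)CCC(C)(C)O[Si](C)(C)C(C)(C)C | intermediate
14 | (3aS,7aR)-6-[2-(tert-butyldimethylsilyloxy)-2-methylpropyl]-3a,7a-dimethyl-1,2,3,3a,4,7a-hexahydro-5H-inden-5-one | O=C1C(CC(C)(C)O[Si](C)(C)C(C)(C)C)=C[C@@]2(C)CCC[C@@]2(C)C1 | intermediate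
15 | 2-methylallylmagnesium chloride | CC(=C)C[Mg]Cl | starting material
16 | (3aS,7aR)-6-[2-(tert-butyldimethylsilyloxy)-2-methylpropyl]-3a,7a-dimethyl-5-(2-methylprop-2-en-1-yl)-2,3,3a,4,5,7a-hexahydro-1H-inden-5-ol (epimers at C5) | OC1(CC(C)=C)C(CC(C)(C)O[Si](C)(C)C(C)(C)C)=C[C@@]2(C)CCC[C@@]2(C)C1 | intermediate
17 | (3aS,7aS)-5-[2-(tert-butyldimethylsilyloxy)-2-methylpropyl]-3a,7a-dimethyl-6-(2-methylprop-2-en-1-yl)-1,2,3,3a,7,7a-hexahydro-4H-inden-4-one | C=C(C)CC1=C(CC(C)(C)O[Si](C)(C)C(C)(C)C)C(=O)[C@@]2(C)CCC[C@@]2(C)C1 | intermediate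
18 | (E)-but-2-enal (crotonaldehyde) | C/C=C/C=O | starting material
19 | (2E)-4-{(3aS,7aS)-5-[2-(tert-butyldimethylsilyloxy)-2-methylpropyl]-3a,7a-dimethyl-4-oxo-2,3,3a,4,7,7a-hexahydro-1H-inden-6-yl}-3-methylbut-2-enal | O=C/C=C(\C)CC1=C(CC(C)(C)O[Si](C)(C)C(C)(C)C)C(=O)[C@@]2(C)CCC[C@@]2(C)C1 | intermediate
20 | 4-methoxy-2-methylphenol | COc1ccc(O)c(C)c1 | starting material
21 | 6-methoxy-8-methyl-2-phenyl-4H-1,3,2-benzodioxaborin carrying at C4 the (E)-2-methyl-3-(indenonyl)prop-1-enyl chain of 19 (epimers at C4) | COc1cc(C)c2OB(c3ccccc3)OC(/C=C(\C)CC3=C(CC(C)(C)O[Si](C)(C)C(C)(C)C)C(=O)[C@@]4(C)CCC[C@@]4(C)C3)c2c1 | intermediate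
22 | vinyl ortho-quinone methide (4-methoxy-2-methyl-6-alkenylidenecyclohexa-2,4-dienone) derived from 20 and 19 | COC1=CC(=CC=C(C)CC2=C(CC(C)(C)O[Si](C)(C)C(C)(C)C)C(=O)[C@@]3(C)CCC[C@@]3(C)C2)C(=O)C(C)=C1 | intermediate
23 | (3aS,7aS)-5-[2-(tert-butyldimethylsilyloxy)-2-methylpropyl]-6-{[(2S)-6-methoxy-2,8-dimethyl-2H-chromen-2-yl]methyl}-3a,7a-dimethyl-1,2,3,3a,7,7a-hexahydro-4H-inden-4-one | COc1cc(C)c2c(c1)C=C[C@](C)(CC1=C(CC(C)(C)O[Si](C)(C)C(C)(C)C)C(=O)[C@@]3(C)CCC[C@@]3(C)C1)O2 | intermediate
24 | (3aS,7aS)-5-[2-(tert-butyldimethylsilyloxy)-2-methylpropyl]-6-{[(2R)-6-methoxy-2,8-dimethyl-3,4-dihydro-2H-chromen-2-yl]methyl}-3a,7a-dimethyl-1,2,3,3a,7,7a-hexahydro-4H-inden-4-one | COc1cc(C)c2c(c1)CC[C@](C)(CC1=C(CC(C)(C)O[Si](C)(C)C(C)(C)C)C(=O)[C@@]3(C)CCC[C@@]3(C)C1)O2 | intermediate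
25 | (3aS,7aS)-5-(2-hydroxy-2-methylpropyl)-6-{[(2R)-6-methoxy-2,8-dimethyl-3,4-dihydro-2H-chromen-2-yl]methyl}-3a,7a-dimethyl-1,2,3,3a,7,7a-hexahydro-4H-inden-4-one | COc1cc(C)c2c(c1)CC[C@](C)(CC1=C(CC(C)(C)O)C(=O)[C@@]3(C)CCC[C@@]3(C)C1)O2 | target

**Step count and risks**

Total: 14 steps. Longest linear sequence: 13 steps (steps 1–4 and 6–14, from 1 to 25); step 5 is a one-step side branch.

Steps most likely to fail:

Step 12 (proposed new method). The facial discrimination in the ring closure may be poor, since methyl and methylene at the cationic terminus differ little. The racemic thermal closure may compete, and the acid may move the enal double bond into conjugation with the enone. The fallback uses known reactions, sets out from 19 and returns at 23. Luche reduction (NaBH4, CeCl3·7H2O, MeOH, −40 °C) gives the (E)-allylic alcohol F1, freed from any Z isomer by chromatography. Sharpless asymmetric epoxidation (Ti(OiPr)4, D-(−)-diethyl tartrate, t-BuOOH, CH2Cl2, −20 °C) gives the (2R,3R)-epoxy alcohol F2, so the reagent sets the future C2. Dess–Martin oxidation gives the epoxy aldehyde F3. Phenol 20 is converted with EtMgBr into bromomagnesium 4-methoxy-2-methylphenoxide F4, which adds ortho-specifically to F3 in toluene to give the epoxy benzylic alcohol F5. Camphorsulfonic acid is then added to the same flask, and the phenol opens the epoxide 6-endo at the tertiary carbon with inversion to give the 3,4-dihydroxychroman F6. Garegg–Samuelsson deoxygenation of the vicinal diol (PPh3, I2, imidazole, toluene, heat) returns to chromene 23.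

Step 3. The base may discriminate the enantiotopic α-protons poorly, or with the opposite sense, and the silyl enol ether may partly equilibrate. The fallback is a classical resolution, sets out from 5 and returns at 8. LDA/TMSCl gives the racemic silyl enol ether F7, and ozonolysis, NaBH4 and acid as in step 4 give the racemic lactone F8. Aminolysis with (R)-1-phenylethylamine and AlMe3 gives two diastereomeric hydroxy amides; the (1S,2S)-hydroxy amide F9 is separated from the (1R,2R)-hydroxy amide F10 by chromatography or crystallisation. Relactonisation of F9 (aq. H2SO4, dioxane, heat) returns 8.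

Step 11. Conversion of the 1,1-disubstituted alkene in the cross-metathesis may be low, ruthenium hydride species may move the double bond into conjugation, and the E/Z mixture may be hard to handle. The fallback builds the enal by carbometalation, sets out from 14 and returns at 19. Propargyl bromide with Mg (HgCl2 cat.) in Et2O gives allenylmagnesium bromide F11, which adds to 14 to give the homopropargylic alcohol F12. Zirconium-catalysed methylalumination (AlMe3, Cp2ZrCl2, CH2Cl2) gives the alkenylalane F13; this is converted with n-BuLi into its ate complex and trapped with paraformaldehyde to give the (E)-allylic diol F14. Pyridinium chlorochromate then oxidises the primary allylic alcohol and transposes the tertiary one in the same flask, returning 19 as the pure E isomer.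

Further compounds
F1 | step 12 | (3aS,7aS)-5-[2-(tert-butyldimethylsilyloxy)-2-methylpropyl]-6-[(2E)-4-hydroxy-2-methylbut-2-en-1-yl]-3a,7a-dimethyl-1,2,3,3a,7,7a-hexahydro-4H-inden-4-one | OC/C=C(\C)CC1=C(CC(C)(C)O[Si](C)(C)C(C)(C)C)C(=O)[C@@]2(C)CCC[C@@]2(C)C1
F2 | step 12 | (3aS,7aS)-5-[2-(tert-butyldimethylsilyloxy)-2-methylpropyl]-6-{[(2R,3R)-3-(hydroxymethyl)-2-methyloxiran-2-yl]methyl}-3a,7a-dimethyl-1,2,3,3a,7,7a-hexahydro-4H-inden-4-one | OC[C@H]1O[C@]1(C)CC2=C(CC(C)(C)O[Si](C)(C)C(C)(C)C)C(=O)[C@@]3(C)CCC[C@@]3(C)C2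
F3 | step 12 | (2S,3R)-3-methyl-3-(indenonylmethyl)oxirane-2-carbaldehyde (epoxy aldehyde from F2) | O=C[C@H]1O[C@]1(C)CC2=C(CC(C)(C)O[Si](C)(C)C(C)(C)C)C(=O)[C@@]3(C)CCC[C@@]3(C)C2
F4 | step 12 | bromomagnesium 4-methoxy-2-methylphenoxide | COc1ccc(O[Mg]Br)c(C)c1
F5 | step 12 | epoxy benzylic alcohol from ortho-hydroxyalkylation of 20 with F3 (epimers at the carbinol carbon) | COc1cc(C)c(O)c(c1)C(O)[C@H]1O[C@]1(C)CC2=C(CC(C)(C)O[Si](C)(C)C(C)(C)C)C(=O)[C@@]3(C)CCC[C@@]3(C)C2
F6 | step 12 | (3aS,7aS)-5-[2-(tert-butyldimethylsilyloxy)-2-methylpropyl]-6-{[(2S,3R)-3,4-dihydroxy-6-methoxy-2,8-dimethyl-3,4-dihydro-2H-chromen-2-yl]methyl}-3a,7a-dimethyl-1,2,3,3a,7,7a-hexahydro-4H-inden-4-one (epimers at C4 of the chroman) | COc1cc(C)c2c(c1)C(O)[C@@H](O)[C@](C)(CC1=C(CC(C)(C)O[Si](C)(C)C(C)(C)C)C(=O)[C@@]3(C)CCC[C@@]3(C)C1)O2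
F7 | step 3 | racemic cis-1,5-dimethyl-3-(trimethylsilyloxy)bicyclo[3.3.0]oct-2-ene | C[Si](C)(C)OC1=CC2(C)CCCC2(C)C1
F8 | step 3 | racemic cis-4a,7a-dimethylhexahydrocyclopenta[c]pyran-3(1H)-one | O=C1CC2(C)CCCC2(C)CO1
F9 | step 3 | 2-[(1S,2S)-2-(hydroxymethyl)-1,2-dimethylcyclopentyl]-N-[(1R)-1-phenylethyl]acetamide | OC[C@@]1(C)CCC[C@@]1(C)CC(=O)N[C@H](C)c1ccccc1
F10 | step 3 | 2-[(1R,2R)-2-(hydroxymethyl)-1,2-dimethylcyclopentyl]-N-[(1R)-1-phenylethyl]acetamide | OC[C@]1(C)CCC[C@]1(C)CC(=O)N[C@H](C)c1ccccc1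
F11 | step 11 | allenylmagnesium bromide | C=C=C[Mg]Br
F12 | step 11 | (3aS,7aR)-6-[2-(tert-butyldimethylsilyloxy)-2-methylpropyl]-3a,7a-dimethyl-5-(prop-2-yn-1-yl)-2,3,3a,4,5,7a-hexahydro-1H-inden-5-ol (epimers at C5) | C#CCC1(O)C(CC(C)(C)O[Si](C)(C)C(C)(C)C)=C[C@@]2(C)CCC[C@@]2(C)C1
F13 | step 11 | (E)-alkenyldimethylalane from methylalumination of F12 (as its dimethylaluminium alkoxide) | C[Al](C)/C=C(\C)CC1(O[Al](C)C)C(CC(C)(C)O[Si](C)(C)C(C)(C)C)=C[C@@]2(C)CCC[C@@]2(C)C1
F14 | step 11 | (3aS,7aR)-6-[2-(tert-butyldimethylsilyloxy)-2-methylpropyl]-5-[(2E)-4-hydroxy-2-methylbut-2-en-1-yl]-3a,7a-dimethyl-2,3,3a,4,5,7a-hexahydro-1H-inden-5-ol (epimers at C5) | OC/C=C(\C)CC1(O)C(CC(C)(C)O[Si](C)(C)C(C)(C)C)=C[C@@]2(C)CCC[C@@]2(C)C1
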